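**Plan**

1. Numbering (ansamycin): C1 = amide C=O, C2–C15 = ansa chain with the C11–O–C15 tetrahydropyran, C16–C21 = quinone (C16 bears C15, C17 OH, C18 and C21 C=O, C19 H, C20 N).
2. Cuts: C2=C3 (ring-closing metathesis) and N–C1 (acylation); C20–N (azide amination); the quinone ring back to a four-membered ring (C18–C19 and C20–C21, i.e. ethyne added to a cyclobutenedione); C15–C16 (anomeric organolithium + squarate); C7–C8 (alkenylmagnesium + α-methoxy aldehyde); C10–C11 (allenylstannane + aldehyde).
3. Enabling feature: in the quinone the alkyl/oxygen pair C16/C17 lies between both carbonyls and C19 is unsubstituted. C16, C17, C18 and C21 are therefore the four carbons of a squarate ester and C19–C20 an added ethynyl group, so a 2-alkyl-3-alkoxy-4-ethynyl-4-hydroxycyclobutenone expands 4 → 6 straight to the quinone oxidation level with all substituents placed.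
4. Forward order: γ-lactone → open chain C11–C15 → tetrahydropyran (lactol, thioacetal) → chain joined at C7–C8 → four-membered ring attached at C15 → expanded to the quinone → N at C20 → macrocycle closed last at C2=C3 → acidolysis.
5. Stereochemistry: C6 from (S)-glycidyl trityl ether; C12 from the (S)-γ-lactone (glutamic acid pool) and C14 by lactone enolate methylation/kinetic protonation; C10/C11 from a chiral allenylstannane (Felkin-matched); C7 by chelate control; C15 by the axial anomeric organolithium (retention); C8=C9 by syn-hydrozirconation; C2=C3 by metathesis.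

Key step: step 22

Remark on the chemistry: di-tert-butyl squarate, (S)-glycidyl trityl ether, (S)-5-(trityloxymethyl)dihydrofuran-2(3H)-one and pent-3-yn-2-one are taken as purchasable. The lactol and the 2-(phenylthio)tetrahydropyrans are anomeric mixtures and the cyclobutenone carbinols are epimeric mixtures, so these centres (erased later) are left undefined in the SMILES. Metal alkoxides that are only protonated at work-up are not listed separately.

Step 1
Reactants: 1 (S)-glycidyl trityl ether
Product: 2 (S)-1-(trityloxy)hex-5-en-2-ol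
Conditions: allylMgBr, CuI (10 mol%), THF, −30 → 0 °C; then H2O
Reagents that add atoms: allylmagnesium bromide, C=CC[Mg]Br
Why: Copper-assisted SN2 opening of the epoxide at its unsubstituted carbon leaves the stereocentre (future C6) untouched.

Step 2
Reactants: 2 (S)-1-(trityloxy)hex-5-en-2-ol
Product: 3 (S)-2-methoxy-1-(trityloxy)hex-5-ene
Conditions: NaH, MeI, THF/DMF, 0 °C → rt
Reagents that add atoms: iodomethane, CI
Why: Williamson etherification of the secondary alkoxide installs the C6 methyl ether without touching the stereocentre.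

Step 3
Reactants: 3 (S)-2-methoxy-1-(trityloxy)hex-5-ene
Product: 4 (S)-2-methoxyhex-5-en-1-ol
Conditions: TsOH·H2O (5 mol%), MeOH/CH2Cl2, rt
Reagents that add atoms: none
Why: Acid-catalysed methanolysis of the trityl ether (via the trityl cation) should free the primary alcohol and leave the methyl ether and alkene intact.

Step 4
Reactants: 4 (S)-2-methoxyhex-5-en-1-ol
Product: 5 (S)-2-methoxyhex-5-enal
Conditions: Dess–Martin periodinane, CH2Cl2, 0 °C → rt; used as crude solution
Reagents that add atoms: none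
Why: Dess–Martin oxidation is non-basic, so the α-alkoxy aldehyde should form without epimerisation.

Step 5
Reactants: 6 pent-3-yn-2-one
Product: 7 (S)-pent-3-yn-2-ol
Conditions: RuCl[(S,S)-TsDPEN](p-cymene) (1 mol%), i-PrOH, rt
Reagents that add atoms: none
Why: Noyori asymmetric transfer hydrogenation of an ynone, in which the (S,S)-catalyst should deliver hydride to give the (S)-propargylic alcohol.

Step 6
Reactants: 7 (S)-pent-3-yn-2-ol
Product: 8 (S)-pent-3-yn-2-yl methanesulfonate
Conditions: MsCl, Et3N, CH2Cl2, −78 → 0 °C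
Reagents that add atoms: methanesulfonyl chloride, CS(=O)(=O)Cl
Why: O-sulfonylation proceeds with retention because the C–O bond is not broken.

Step 7
Reactants: 8 (S)-pent-3-yn-2-yl methanesulfonate
Product: 9 (aR)-tributyl(penta-2,3-dien-2-yl)stannane
Conditions: Bu3SnH, LDA, THF, 0 °C; CuBr·SMe2, −78 °C; then 8, −78 °C
Reagents that add atoms: tributyltin hydride, CCCC[SnH](CCCC)CCCC
Why: Anti-SN2′ displacement of the propargylic mesylate by the stannylcopper reagent transfers the central chirality to the allene axis.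

Step 8
Reactants: 10 (S)-5-(trityloxymethyl)dihydrofuran-2(3H)-one
Product: 12 (3R,5S)-3-methyl-5-(trityloxymethyl)dihydrofuran-2(3H)-one (trans), via lithium enolate 11 (not isolated)
Conditions: LDA, THF, −78 °C; MeI, −78 → −40 °C
Reagents that add atoms: iodomethane, CI
Why: Lactone enolate alkylation occurs anti to the bulky trityloxymethyl group and gives the trans lactone.

Step 9
Reactants: 12 (3R,5S)-3-methyl-5-(trityloxymethyl)dihydrofuran-2(3H)-one
Product: 14 (3S,5S)-3-methyl-5-(trityloxymethyl)dihydrofuran-2(3H)-one (cis), via lithium enolate 13 (not isolated)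
Conditions: LDA, THF, −78 °C; then 2,6-di-tert-butyl-4-methylphenol, −78 °C
Reagents that add atoms: none
Why: Kinetic protonation of the enolate by a bulky phenol from the face opposite the trityloxymethyl group places the methyl group cis and sets C14.

Step 10
Reactants: 14 (3S,5S)-3-methyl-5-(trityloxymethyl)dihydrofuran-2(3H)-one
Product: 15 (2S,4S)-4-hydroxy-N-methoxy-N,2-dimethyl-5-(trityloxy)pentanamide
Conditions: MeNH(OMe)·HCl, i-PrMgCl, THF, −20 → 0 °C; then H2O
Reagents that add atoms: N,O-dimethylhydroxylamine hydrochloride, CNOC.Cl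
Why: Weinreb aminolysis of the lactone by the magnesium amide frees the C12 hydroxyl and keeps C15 at the acyl level, and at low temperature the α-centre should not epimerise.

Step 11
Reactants: 15 (2S,4S)-4-hydroxy-N-methoxy-N,2-dimethyl-5-(trityloxy)pentanamide
Product: 16 (2S,4S)-N,4-dimethoxy-N,2-dimethyl-5-(trityloxy)pentanamide
Conditions: MeI, Ag2O, 4 Å MS, Et2O, rt, dark
Reagents that add atoms: iodomethane, CI
Why: Purdie methylation is non-basic, so the γ-hydroxy amide should be etherified (C12–OMe) without relactonisation or epimerisation.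

Step 12
Reactants: 16 (2S,4S)-N,4-dimethoxy-N,2-dimethyl-5-(trityloxy)pentanamide
Product: 17 (2S,4S)-5-hydroxy-N,4-dimethoxy-N,2-dimethylpentanamide
Conditions: TsOH·H2O (5 mol%), MeOH/CH2Cl2, 0 °C
Reagents that add atoms: none
Why: Mild acid methanolysis of the trityl ether frees the C11 alcohol while the Weinreb amide is inert to alcoholysis at this temperature.

Step 13
Reactants: 17 (2S,4S)-5-hydroxy-N,4-dimethoxy-N,2-dimethylpentanamide
Product: 18 (2S,4S)-N,4-dimethoxy-N,2-dimethyl-5-oxopentanamide
Conditions: Dess–Martin periodinane, CH2Cl2, 0 °C → rt; used crude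
Reagents that add atoms: none
Why: Neutral Dess–Martin oxidation should give the α-methoxy aldehyde without epimerisation at C12.

Step 14
Reactants: 18 (2S,4S)-N,4-dimethoxy-N,2-dimethyl-5-oxopentanamide and 9 (aR)-tributyl(penta-2,3-dien-2-yl)stannane
Product: 19 (2S,4S,5R,6S)-5-hydroxy-N,4-dimethoxy-N,2,6-trimethylnon-7-ynamide
Conditions: BF3·OEt2 (2.5 equiv), CH2Cl2, −78 °C
Reagents that add atoms: none
Why: Marshall propargylation (anti-SE2′ addition of the allenylstannane through an open transition state) sets C10 from the allene axis and gives the 10,11-syn adduct, while Felkin–Anh addition to the non-chelated α-methoxy aldehyde gives 11,12-anti, a matched pair.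

Step 15
Reactants: 19 (2S,4S,5R,6S)-5-hydroxy-N,4-dimethoxy-N,2,6-trimethylnon-7-ynamide
Product: 20 (3S,5S,6R)-5-methoxy-3-methyl-6-[(S)-pent-3-yn-2-yl]tetrahydro-2H-pyran-2-ol (lactol)
Conditions: DIBAL-H (2.5 equiv), THF, −78 °C; Rochelle salt
Reagents that add atoms: none
Why: The Weinreb amide is reduced through its stable chelate to the C15 aldehyde, which closes on the C11 hydroxyl to the six-membered lactol.

Step 16
Reactants: 20 (3S,5S,6R)-5-methoxy-3-methyl-6-[(S)-pent-3-yn-2-yl]tetrahydro-2H-pyran-2-ol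
Product: 21 (3S,5S,6R)-5-methoxy-3-methyl-6-[(S)-pent-3-yn-2-yl]-2-(phenylthio)tetrahydro-2H-pyran
Conditions: PhSH (1.2 equiv), BF3·OEt2 (0.3 equiv), CH2Cl2, −40 → 0 °C
Reagents that add atoms: thiophenol, Sc1ccccc1
Why: Lewis-acid thioglycosidation through the cyclic oxocarbenium ion gives the O,S-acetal, whose anomeric ratio is irrelevant because C15 is reset in step 20.

Step 17
Reactants: 21 (3S,5S,6R)-5-methoxy-3-methyl-6-[(S)-pent-3-yn-2-yl]-2-(phenylthio)tetrahydro-2H-pyran
Product: 23 (3S,5S,6R)-6-[(2S,3E)-4-iodopent-3-en-2-yl]-5-methoxy-3-methyl-2-(phenylthio)tetrahydro-2H-pyran, via alkenylzirconocene chloride 22 (not isolated)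
Conditions: Cp2Zr(H)Cl (2.5 equiv), THF, 50 °C; then I2 (titrated), 0 °C
Reagents that add atoms: iodine, II
Why: Syn-hydrozirconation under equilibrating conditions puts zirconium on the methyl-bearing carbon remote from the branched C10, and iodinolysis with retention gives the (E)-iodide.

Step 18
Reactants: 23 (3S,5S,6R)-6-[(2S,3E)-4-iodopent-3-en-2-yl]-5-methoxy-3-methyl-2-(phenylthio)tetrahydro-2H-pyran and 5 (S)-2-methoxyhex-5-enal
Product: 26 C3–C15 allylic alcohol (6S,7S,8E), via vinyllithium 24 (not isolated), via vinylmagnesium bromide 25 (not isolated)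
Conditions: t-BuLi (2.1 equiv), Et2O, −78 °C; MgBr2·OEt2; then 5·MgBr2 in CH2Cl2, −78 °C; then H2O
Reagents that add atoms: none
Why: Iodine–lithium exchange and transmetalation occur with retention of alkene geometry, and Cram-chelate addition (magnesium bridging C7=O and the C6 methoxy, attack anti to the C5 chain) should give the 6,7-syn carbinol (7S).

Step 19
Reactants: 26 C3–C15 allylic alcohol (6S,7S,8E)
Product: 27 C7 triethylsilyl ether of 26
Conditions: TESCl, imidazole, DMAP (cat.), DMF, 0 °C → rt
Reagents that add atoms: chlorotriethylsilane, CC[Si](Cl)(CC)CC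
Why: Silylation of the only free hydroxyl gives an ether that survives organolithium, Grignard and thermal steps and falls off in the final acidolysis.

Step 20
Reactants: 27 C7 triethylsilyl ether and 28 di-tert-butyl squarate
Product: 31 3-tert-butoxy-4-(tetrahydropyran-2-yl)cyclobut-3-ene-1,2-dione (C15 axial), via axial 2-lithiotetrahydropyran 29 (not isolated), via lithium alkoxide adduct 30 (not isolated)
Conditions: LiDBB (2.1 equiv, titrated), THF, −78 °C; then 28, −78 °C; then TFAA (2.5 equiv), −78 → 0 °C; aqueous work-up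
Reagents that add atoms: none
Why: Reductive lithiation of the 2-(phenylthio)tetrahydropyran gives, through the anomeric radical, the configurationally stable axial organolithium from either anomer, which adds 1,2 to the squarate with retention (C15–C16 bond axial, trans to the C11 chain), and trifluoroacetylation of the alkoxide triggers ionisation and loss of isobutene to the cyclobutenedione, the established squarate-to-3-alkoxy-4-alkylcyclobutenedione sequence.

Step 21
Reactants: 31 3-tert-butoxy-4-(tetrahydropyran-2-yl)cyclobut-3-ene-1,2-dione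
Product: 32 3-tert-butoxy-4-ethynyl-4-hydroxy-2-(tetrahydropyran-2-yl)cyclobut-2-en-1-one
Conditions: ethynylmagnesium bromide (1.5 equiv), THF, −78 → −40 °C; then H2O
Reagents that add atoms: ethynylmagnesium bromide, C#C[Mg]Br
Why: 1,2-Addition takes place at the carbonyl next to the tert-butoxy-bearing carbon (C18), since the other carbonyl is a deactivated vinylogous ester, the known regiochemistry for 3-alkoxycyclobutenediones.

Step 22
Reactants: 32 3-tert-butoxy-4-ethynyl-4-hydroxy-2-(tetrahydropyran-2-yl)cyclobut-2-en-1-one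
Product: 35 2-tert-butoxy-3-(tetrahydropyran-2-yl)-1,4-benzoquinone, via enynylketene 33 (not isolated), via aryl σ-oxyl diradical 34 (not isolated)
Conditions: toluene (degassed, 5 mM), 100 °C
Reagents that add atoms: none
Why: On heating, the cyclobutenone opens by 4π-electrocyclic cleavage of the C18–C21 bond (hydroxyl rotating outward, ethynyl inward) to the (Z)-enynylketene 33, whose ketene carbon C21 bonds to the terminal alkyne carbon C20 to give the aryl σ/phenoxyl diradical 34, and transfer of the hydroxyl hydrogen to C19 delivers quinone 35. The closest known reaction type is the Moore rearrangement of squarate-derived 4-alkynyl-4-hydroxycyclobutenones to 1,4-benzoquinones. The one ring that forms, the six-membered carbocycle C16–C21, closes by 6-endo attack of the ketene on the alkyne (C20–C21 bond), which expands the four-membered ring by the two ethynyl carbons. No stereocentre is created: the carbinol centre is destroyed and the C15 centre, which is not involved, should be retained under neutral thermal conditions. The selectivity needed is six- over five-membered closure (alkylidenecyclopentenedione), and it is secured by the unsubstituted alkyne terminus, which offers no radical stabilisation for the exo mode; the substituent pattern (C15 on C16 next to C21, tert-butoxy on C17) follows from the order of the two additions to the squarate in steps 20 and 21. The quinone arises directly, so no hydroquinone with an ionisable ortho-hydroxybenzylic C15–O bond is passed.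

Step 23
Reactants: 35 2-tert-butoxy-3-(tetrahydropyran-2-yl)-1,4-benzoquinone
Product: 37 5-amino-2-tert-butoxy-3-(tetrahydropyran-2-yl)-1,4-benzoquinone, via azidohydroquinone 36 (not isolated)
Conditions: NaN3 (3 equiv), AcOH (3 equiv), THF/H2O, rt
Reagents that add atoms: sodium azide, [Na+].[N-]=[N+]=[N-]
Why: Hydrazoic acid adds in conjugate fashion to the enone of the carbonyl not deactivated by the vinylogous ester (C18=O, attack at C20, para to C17), and the azidohydroquinone then loses N2 by internal redox to the aminoquinone, the known azide amination of 2-alkoxyquinones at C5.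

Step 24
Reactants: 37 5-amino-2-tert-butoxy-3-(tetrahydropyran-2-yl)-1,4-benzoquinone
Product: 38 N-(quinon-2-yl)methacrylamide seco compound
Conditions: methacryloyl chloride (3 equiv), pyridine, DMAP (0.2 equiv), BHT (trace), CH2Cl2, 0 °C → rt
Reagents that add atoms: methacryloyl chloride, CC(=C)C(Cl)=O
Why: N-Acylation of the quinone-bound amine by the acylpyridinium salt should be clean because this nitrogen is the only free nucleophile in the molecule.

Step 25
Reactants: 38 N-(quinon-2-yl)methacrylamide seco compound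
Product: 39 macrolactam with 17-O-tert-butyl and 7-O-triethylsilyl groups
Conditions: Grubbs second-generation catalyst (15 mol%), toluene (1 mM), 80 °C
Reagents that add atoms: none
Why: Ring-closing metathesis starts at the terminal alkene and closes onto the methacrylamide with loss of ethylene, the (E)-2-methyl enamide being the kinetically and thermodynamically preferred geometry while the quinone suppresses ruthenium hydride isomerisation.

Step 26
Reactants: 39 macrolactam with 17-O-tert-butyl and 7-O-triethylsilyl groups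
Product: 40 CNP0204467.1
Conditions: TFA/CH2Cl2 (1:4), H2O (5 equiv), 0 °C
Reagents that add atoms: none
Why: Acidolysis cleaves the vinylogous tert-butyl ester (loss of isobutene) to the hydroxyquinone and hydrolyses the triethylsilyl ether, while the electron-poor quinone keeps the C15–O bond from ionising.

**Compound list**

1 | (S)-glycidyl trityl ether | C1O[C@@H]1COC(c1ccccc1)(c1ccccc1)c1ccccc1 | starting material
2 | (S)-1-(trityloxy)hex-5-en-2-ol | C=CCC[C@H](O)COC(c1ccccc1)(c1ccccc1)c1ccccc1 | intermediate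
3 | (S)-2-methoxy-1-(trityloxy)hex-5-ene | C=CCC[C@H](OC)COC(c1ccccc1)(c1ccccc1)c1ccccc1 | intermediate
4 | (S)-2-methoxyhex-5-en-1-ol | C=CCC[C@H](OC)CO | intermediate
5 | (S)-2-methoxyhex-5-enal | C=CCC[C@H](OC)C=O | intermediate
6 | pent-3-yn-2-one | CC#CC(C)=O | starting material
7 | (S)-pent-3-yn-2-ol | CC#C[C@H](C)O | intermediate
8 | (S)-pent-3-yn-2-yl methanesulfonate | CC#C[C@H](C)OS(C)(=O)=O | intermediate
9 | (aR)-tributyl(penta-2,3-dien-2-yl)stannane | [H]C(C)=[C@@]=C(C)[Sn](CCCC)(CCCC)CCCC | intermediate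
10 | (S)-5-(trityloxymethyl)dihydrofuran-2(3H)-one | O=C1CC[C@@H](COC(c2ccccc2)(c2ccccc2)c2ccccc2)O1 | starting material
11 | lithium enolate of 10 (not isolated) | [Li]OC1=CC[C@@H](COC(c2ccccc2)(c2ccccc2)c2ccccc2)O1 | intermediate
12 | (3R,5S)-3-methyl-5-(trityloxymethyl)dihydrofuran-2(3H)-one (trans) | C[C@@H]1C[C@@H](COC(c2ccccc2)(c2ccccc2)c2ccccc2)OC1=O | intermediate
13 | lithium enolate of 12 (not isolated) | [Li]OC1=C(C)C[C@@H](COC(c2ccccc2)(c2ccccc2)c2ccccc2)O1 | intermediate
14 | (3S,5S)-3-methyl-5-(trityloxymethyl)dihydrofuran-2(3H)-one (cis) | C[C@H]1C[C@@H](COC(c2ccccc2)(c2ccccc2)c2ccccc2)OC1=O | intermediate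
15 | (2S,4S)-4-hydroxy-N-methoxy-N,2-dimethyl-5-(trityloxy)pentanamide | CON(C)C(=O)[C@@H](C)C[C@H](O)COC(c1ccccc1)(c1ccccc1)c1ccccc1 | intermediate
16 | (2S,4S)-N,4-dimethoxy-N,2-dimethyl-5-(trityloxy)pentanamide | CON(C)C(=O)[C@@H](C)C[C@H](OC)COC(c1ccccc1)(c1ccccc1)c1ccccc1 | intermediate
17 | (2S,4S)-5-hydroxy-N,4-dimethoxy-N,2-dimethylpentanamide | CON(C)C(=O)[C@@H](C)C[C@H](OC)CO | intermediate
18 | (2S,4S)-N,4-dimethoxy-N,2-dimethyl-5-oxopentanamide | CON(C)C(=O)[C@@H](C)C[C@H](OC)C=O | intermediate
19 | (2S,4S,5R,6S)-5-hydroxy-N,4-dimethoxy-N,2,6-trimethylnon-7-ynamide | CON(C)C(=O)[C@@H](C)C[C@H](OC)[C@H](O)[C@@H](C)C#CC | intermediate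
20 | (3S,5S,6R)-5-methoxy-3-methyl-6-[(S)-pent-3-yn-2-yl]tetrahydro-2H-pyran-2-ol (anomers) | CO[C@H]1C[C@H](C)C(O)O[C@@H]1[C@@H](C)C#CC | intermediate
21 | (3S,5S,6R)-5-methoxy-3-methyl-6-[(S)-pent-3-yn-2-yl]-2-(phenylthio)tetrahydro-2H-pyran (anomers) | CO[C@H]1C[C@H](C)C(Sc2ccccc2)O[C@@H]1[C@@H](C)C#CC | intermediate
22 | (E)-alkenylzirconocene chloride from 21 (not isolated; cyclopentadienyl rings drawn σ-bound) | CO[C@H]1C[C@H](C)C(Sc2ccccc2)O[C@@H]1[C@@H](C)/C=C(\C)[Zr](Cl)(C2C=CC=C2)C2C=CC=C2 | intermediate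
23 | (3S,5S,6R)-6-[(2S,3E)-4-iodopent-3-en-2-yl]-5-methoxy-3-methyl-2-(phenylthio)tetrahydro-2H-pyran | CO[C@H]1C[C@H](C)C(Sc2ccccc2)O[C@@H]1[C@@H](C)/C=C(\C)I | intermediate
24 | vinyllithium from 23 (not isolated) | CO[C@H]1C[C@H](C)C(Sc2ccccc2)O[C@@H]1[C@@H](C)/C=C(\C)[Li] | intermediate
25 | vinylmagnesium bromide from 24 (not isolated) | CO[C@H]1C[C@H](C)C(Sc2ccccc2)O[C@@H]1[C@@H](C)/C=C(\C)[Mg]Br | intermediate
26 | C3–C15 allylic alcohol (6S,7S,8E): 2-(phenylthio)tetrahydropyran carrying the C10–C3 chain with 7-OH, 6-OMe and terminal alkene | CO[C@H]1C[C@H](C)C(Sc2ccccc2)O[C@@H]1[C@@H](C)/C=C(\C)[C@H](O)[C@@H](OC)CCC=C | intermediate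
27 | C7 triethylsilyl ether of 26 | CO[C@H]1C[C@H](C)C(Sc2ccccc2)O[C@@H]1[C@@H](C)/C=C(\C)[C@H](O[Si](CC)(CC)CC)[C@@H](OC)CCC=C | intermediate
28 | di-tert-butyl squarate (3,4-di-tert-butoxycyclobut-3-ene-1,2-dione) | CC(C)(C)OC1=C(OC(C)(C)C)C(=O)C1=O | starting material
29 | axial 2-lithiotetrahydropyran from 27 (not isolated) | CO[C@H]1C[C@H](C)[C@@H]([Li])O[C@@H]1[C@@H](C)/C=C(\C)[C@H](O[Si](CC)(CC)CC)[C@@H](OC)CCC=C | intermediate
30 | lithium alkoxide of the squarate 1,2-adduct (not isolated) | CO[C@H]1C[C@H](C)[C@@H](C2(O[Li])C(OC(C)(C)C)=C(OC(C)(C)C)C2=O)O[C@@H]1[C@@H](C)/C=C(\C)[C@H](O[Si](CC)(CC)CC)[C@@H](OC)CCC=C | intermediate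
31 | 3-tert-butoxy-4-(tetrahydropyran-2-yl)cyclobut-3-ene-1,2-dione, C15 axial (S) | CO[C@H]1C[C@H](C)[C@@H](C2=C(OC(C)(C)C)C(=O)C2=O)O[C@@H]1[C@@H](C)/C=C(\C)[C@H](O[Si](CC)(CC)CC)[C@@H](OC)CCC=C | intermediate
32 | 3-tert-butoxy-4-ethynyl-4-hydroxy-2-(tetrahydropyran-2-yl)cyclobut-2-en-1-one (carbinol epimers) | CO[C@H]1C[C@H](C)[C@@H](C2=C(OC(C)(C)C)C(O)(C#C)C2=O)O[C@@H]1[C@@H](C)/C=C(\C)[C@H](O[Si](CC)(CC)CC)[C@@H](OC)CCC=C | intermediate
33 | (Z)-enynylketene from ring opening of 32 (not isolated) | CO[C@H]1C[C@H](C)[C@@H](C(=C=O)/C(OC(C)(C)C)=C(/O)C#C)O[C@@H]1[C@@H](C)/C=C(\C)[C@H](O[Si](CC)(CC)CC)[C@@H](OC)CCC=C | intermediate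
34 | aryl σ-radical/phenoxyl diradical (not isolated) | CO[C@H]1C[C@H](C)[C@@H](c2c(OC(C)(C)C)c(O)[c]cc2[O])O[C@@H]1[C@@H](C)/C=C(\C)[C@H](O[Si](CC)(CC)CC)[C@@H](OC)CCC=C | intermediate
35 | 2-tert-butoxy-3-(tetrahydropyran-2-yl)-1,4-benzoquinone | CO[C@H]1C[C@H](C)[C@@H](C2=C(OC(C)(C)C)C(=O)C=CC2=O)O[C@@H]1[C@@H](C)/C=C(\C)[C@H](O[Si](CC)(CC)CC)[C@@H](OC)CCC=C | intermediate
36 | azidohydroquinone (not isolated) | CO[C@H]1C[C@H](C)[C@@H](c2c(OC(C)(C)C)c(O)cc(N=[N+]=[N-])c2O)O[C@@H]1[C@@H](C)/C=C(\C)[C@H](O[Si](CC)(CC)CC)[C@@H](OC)CCC=C | intermediate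
37 | 5-amino-2-tert-butoxy-3-(tetrahydropyran-2-yl)-1,4-benzoquinone | CO[C@H]1C[C@H](C)[C@@H](C2=C(OC(C)(C)C)C(=O)C=C(N)C2=O)O[C@@H]1[C@@H](C)/C=C(\C)[C@H](O[Si](CC)(CC)CC)[C@@H](OC)CCC=C | intermediate
38 | N-(quinon-2-yl)methacrylamide seco compound | CO[C@H]1C[C@H](C)[C@@H](C2=C(OC(C)(C)C)C(=O)C=C(NC(=O)C(C)=C)C2=O)O[C@@H]1[C@@H](C)/C=C(\C)[C@H](O[Si](CC)(CC)CC)[C@@H](OC)CCC=C | intermediate
39 | macrolactam with 17-O-tert-butyl and 7-O-triethylsilyl groups | CO[C@H]1C[C@H](C)[C@@H]2O[C@@H]1[C@@H](C)/C=C(\C)[C@H](O[Si](CC)(CC)CC)[C@@H](OC)CC/C=C(\C)C(=O)NC1=CC(=O)C(OC(C)(C)C)=C2C1=O | intermediate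
40 | CNP0204467.1 | CO[C@H]1C[C@H](C)[C@@H]2O[C@@H]1[C@@H](C)/C=C(\C)[C@H](O)[C@@H](OC)CC/C=C(\C)C(=O)NC1=CC(=O)C(O)=C2C1=O | target

**Step count and risks**

Total steps: 26. Longest linear sequence: 19 steps (steps 8–26, from lactone 10).

Risk 1, step 25 (ring-closing metathesis). The 1,1-disubstituted, amide-conjugated olefin may engage too slowly, so that intermolecular metathesis to dimers or closure to the (Z)-enamide competes. The fallback sets out from aminoquinone 37 and builds the macrocycle at the amide bond instead. Cross-metathesis with methacrolein (Hoveyda–Grubbs II, CH2Cl2, 40 °C) should give the (E)-enal aminoquinone F1. Pinnick oxidation (NaClO2, NaH2PO4, 2-methyl-2-butene) should give the seco acid F2. EDC and pentafluorophenol should give the pentafluorophenyl ester F3, which is expected to be stable because the quinone-bound amine is too poor a nucleophile to self-condense. Brief reduction with Na2S2O4 (degassed EtOAc/pH 7 buffer, high dilution) unmasks the nucleophilic aminohydroquinone, which should lactamise onto the active ester to the hydroquinone macrolactam F4. Air oxidation then returns to 39. The hydroquinone stage is kept short because its ortho-hydroxybenzylic C15–O bond could ionise.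

Risk 2, step 20 (reductive lithiation, squarate addition and rearrangement in one flask). Electron transfer to other sites, protonation or axial-to-equatorial equilibration of the organolithium, or attack of thiolate on the squarate may erode the union. The fallback sets out from 27 and separates the events. Reductive lithiation followed by Bu3SnCl should give the isolable axial stannane F5. Tin–lithium exchange (n-BuLi, THF, −78 °C, retention) regenerates 29 free of thiolate and arene. Addition to 28 and aqueous quench should give the neutral carbinol F6, which is purified. Separate treatment with TFAA and 2,6-lutidine returns to 31.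

Risk 3, step 24 (N-acylation of the aminoquinone). The vinylogous-amide nitrogen may acylate incompletely, and forcing conditions could polymerise the methacryloyl unit or cleave the tert-butyl group. The fallback sets out from 37. Reduction with Na2S2O4 should give the aminohydroquinone F7, whose nitrogen is an ordinary aminophenol nitrogen. Methacrylic anhydride in EtOAc/aqueous NaHCO3 should acylate it selectively on nitrogen to the amidohydroquinone F8. Air oxidation returns to 38.

**Further compounds**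

F1 | step 25 | (E)-enal aminoquinone from cross-metathesis of 37 with methacrolein | CO[C@H]1C[C@H](C)[C@@H](C2=C(OC(C)(C)C)C(=O)C=C(N)C2=O)O[C@@H]1[C@@H](C)/C=C(\C)[C@H](O[Si](CC)(CC)CC)[C@@H](OC)CC/C=C(\C)C=O
F2 | step 25 | seco acid aminoquinone | CO[C@H]1C[C@H](C)[C@@H](C2=C(OC(C)(C)C)C(=O)C=C(N)C2=O)O[C@@H]1[C@@H](C)/C=C(\C)[C@H](O[Si](CC)(CC)CC)[C@@H](OC)CC/C=C(\C)C(O)=O
F3 | step 25 | pentafluorophenyl ester of F2 | CO[C@H]1C[C@H](C)[C@@H](C2=C(OC(C)(C)C)C(=O)C=C(N)C2=O)O[C@@H]1[C@@H](C)/C=C(\C)[C@H](O[Si](CC)(CC)CC)[C@@H](OC)CC/C=C(\C)C(=O)Oc1c(F)c(F)c(F)c(F)c1F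
F4 | step 25 | hydroquinone macrolactam | CO[C@H]1C[C@H](C)[C@@H]2O[C@@H]1[C@@H](C)/C=C(\C)[C@H](O[Si](CC)(CC)CC)[C@@H](OC)CC/C=C(\C)C(=O)Nc1cc(O)c(OC(C)(C)C)c2c1O
F5 | step 20 | axial 2-(tributylstannyl)tetrahydropyran | CO[C@H]1C[C@H](C)[C@@H]([Sn](CCCC)(CCCC)CCCC)O[C@@H]1[C@@H](C)/C=C(\C)[C@H](O[Si](CC)(CC)CC)[C@@H](OC)CCC=C
F6 | step 20 | 4-hydroxy-2,3-di-tert-butoxy-4-(tetrahydropyran-2-yl)cyclobut-2-en-1-one | CO[C@H]1C[C@H](C)[C@@H](C2(O)C(OC(C)(C)C)=C(OC(C)(C)C)C2=O)O[C@@H]1[C@@H](C)/C=C(\C)[C@H](O[Si](CC)(CC)CC)[C@@H](OC)CCC=C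
F7 | step 24 | aminohydroquinone from 37 | CO[C@H]1C[C@H](C)[C@@H](c2c(OC(C)(C)C)c(O)cc(N)c2O)O[C@@H]1[C@@H](C)/C=C(\C)[C@H](O[Si](CC)(CC)CC)[C@@H](OC)CCC=C
F8 | step 24 | N-methacryloyl aminohydroquinone | CO[C@H]1C[C@H](C)[C@@H](c2c(OC(C)(C)C)c(O)cc(NC(=O)C(C)=C)c2O)O[C@@H]1[C@@H](C)/C=C(\C)[C@H](O[Si](CC)(CC)CC)[C@@H](OC)CCC=C
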